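The target is disconnected through ring A of the flavone: the C7–C8 and C5–C6 bonds are made last, on a pyranone that already holds O1, C2 with ring B, C3 and C4. The feature exploited is the 1,3-dioxygenation of ring A, in which C5 and C7 are at the carbonyl oxidation level, C6 bears the cyclohexylmethyl side chain and C8 is a CH; C8 therefore maps onto a pyranone 2-methyl group, C5 onto a 3-ester and C6–C7 onto a 3-substituted propanoyl unit. One operation acylates the lateral dienolate and closes and aromatises ring A. Its precursors are a bis-SEM-protected 6-aryl-2-methyl-4-pyranone-3-carboxylate and an enantiopure, silyl-protected Weinreb amide.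

Key step: step 11

Assumption: the sense of induction of the (S,R,R)-phosphoramidite ligand and of the (R)-oxazaborolidine is taken from their established models (cyclohexenone; ketones with an unsaturated large group); should either prove opposite on these substrates, the enantiomeric catalyst is used.

Abbreviations: SEM = 2-(trimethylsilyl)ethoxymethyl (CH2OCH2CH2SiMe3); TBS = tert-butyldimethylsilyl; LDA = LiN(i-Pr)2; TBAF = Bu4NF.

**Route**

Step 1
Reactants: 1 3,4-dihydroxybenzaldehyde
Product: 2 3,4-bis(SEM-oxy)benzaldehyde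
Conditions: SEMCl (2.4 equiv), i-Pr2NEt (3 equiv), CH2Cl2, 0 °C → rt
Reagents that add atoms: 2-(trimethylsilyl)ethoxymethyl chloride, C[Si](C)(C)CCOCCl
Why: O-alkylation of both phenols by the reactive chloromethyl ether gives acetal ethers that are inert to the organolithium, amide-base and amine conditions used later and are cleaved by fluoride.

Step 2
Reactants: 2 3,4-bis(SEM-oxy)benzaldehyde
Product: 3 4-(2,2-dibromoethenyl)-1,2-bis(SEM-oxy)benzene
Conditions: CBr4 (2 equiv), PPh3 (4 equiv), Et3N, CH2Cl2, 0 °C
Reagents that add atoms: carbon tetrabromide, BrC(Br)(Br)Br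
Why: Corey–Fuchs dibromo-olefination, a Wittig reaction of the ylide Ph3P=CBr2 with the aldehyde, run amine-buffered so that the SEM acetals are spared.

Step 3
Reactants: 3 4-(2,2-dibromoethenyl)-1,2-bis(SEM-oxy)benzene
Product: 4 3-[3,4-bis(SEM-oxy)phenyl]prop-2-ynoic acid
Conditions: n-BuLi (2.2 equiv), THF, −78 °C; CO2, −78 °C → rt; cold 0.5 M HCl to pH 2, immediate extraction
Reagents that add atoms: carbon dioxide, O=C=O
Why: second stage of the Corey–Fuchs sequence, in which bromine–lithium exchange and elimination give the lithium acetylide that is carboxylated by CO2, the brief cold acidification being strong enough to free the arylpropynoic acid yet too mild to open the SEM acetals.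

Step 4
Reactants: 4 3-[3,4-bis(SEM-oxy)phenyl]prop-2-ynoic acid; 5 methyl acetoacetate
Product: 7 methyl 2-acetyl-5-[3,4-bis(SEM-oxy)phenyl]-3-oxopent-4-ynoate, via arylpropynoyl chloride 6 (not isolated)
Conditions: Me2C=C(Cl)NMe2 (1.1 equiv), CH2Cl2, 0 °C → rt; then added to 5, MgCl2, pyridine, CH2Cl2, 0 °C → rt; aq. citric acid work-up
Reagents that add atoms: none
Why: the α-chloroenamine forms the acid chloride without releasing HCl, and the magnesium chelate of the β-keto ester is acylated at carbon (magnesium-mediated C-acylation of a β-keto ester by an acid chloride).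

Step 5
Reactants: 7 methyl 2-acetyl-5-[3,4-bis(SEM-oxy)phenyl]-3-oxopent-4-ynoate
Product: 8 methyl 6-[3,4-bis(SEM-oxy)phenyl]-2-methyl-4-oxo-4H-pyran-3-carboxylate
Conditions: DMAP (0.2 equiv), DMF, 40 °C
Reagents that add atoms: none
Why: 6-endo-dig oxa-Michael cycloisomerisation of the enolised acetyl oxygen onto the aryl-bearing alkyne carbon (classical γ-pyrone formation from alkynoyl β-dicarbonyl compounds), with nucleophilic amine catalysis favouring the six- over the five-membered closure.

Step 6
Reactants: 9 (1-ethoxycyclopropoxy)trimethylsilane; 10 4,4-dimethylcyclohex-2-en-1-one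
Product: 13 ethyl 3-[(1R)-6,6-dimethyl-3-(trimethylsilyloxy)cyclohex-2-en-1-yl]propanoate, via zinc homoenolate 11 (not isolated), via zinc enolate 12 (not isolated)
Conditions: 9 (2.6 equiv), ZnCl2 (1.3 equiv), Et2O, rt; volatiles removed in vacuo; residue in toluene added to 10 (1.0 equiv), Cu(OTf)2 (3 mol %), (S,R,R)-phosphoramidite [(S)-1,1'-binaphthyl-2,2'-diyl N,N-bis((R)-1-phenylethyl)phosphoramidite] (6 mol %), toluene, −30 → 0 °C; then Me3SiOTf, −30 °C → rt; Et3N, pentane, filtration
Reagents that add atoms: trimethylsilyl trifluoromethanesulfonate, C[Si](C)(C)OS(=O)(=O)C(F)(F)F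
Why: zinc chloride opens two molecules of the siloxycyclopropane to the chelated bis-homoenolate zinc (Nakamura–Kuwajima homoenolate formation), and once the chlorosilane has been pumped off this functionalised dialkylzinc transfers one alkyl group in a copper-catalysed enantioselective conjugate addition to the cyclic enone, in which the copper catalyst carrying the chiral phosphoramidite selects the enone face and so sets the ring stereocentre next to the gem-dimethyl carbon as R, before the silyl triflate traps the regiodefined zinc enolate as its silyl ether.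

Step 7
Reactants: 13 ethyl 3-[(1R)-6,6-dimethyl-3-(trimethylsilyloxy)cyclohex-2-en-1-yl]propanoate
Product: 16 ethyl 3-[(1S)-6,6-dimethyl-2-methylidene-3-oxocyclohexyl]propanoate, via Mannich base 14 (not isolated), via ammonium iodide 15 (not isolated)
Conditions: CH2=NMe2+ I−, CH2Cl2, rt; aq. NaHCO3; MeI, Et2O/MeOH, rt; aq. NaHCO3, CH2Cl2, rt; used at once in step 8
Reagents that add atoms: dimethyl(methylidene)ammonium iodide, C=[N+](C)C.[I-]
Why: Mannich reaction of the silyl enol ether places the aminomethyl group only at C2, and N-methylation followed by mild-base E1cB elimination gives the α-methylene ketone without epimerising the neighbouring stereocentre, whose descriptor changes from R to S only through the CIP priorities.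

Step 8
Reactants: 16 ethyl 3-[(1S)-6,6-dimethyl-2-methylidene-3-oxocyclohexyl]propanoate
Product: 17 ethyl 3-[(1S,3S)-3-hydroxy-6,6-dimethyl-2-methylidenecyclohexyl]propanoate
Conditions: (R)-2-methyl-CBS-oxazaborolidine (0.3 equiv), catecholborane (1.5 equiv), toluene, −78 °C
Reagents that add atoms: none
Why: Corey–Bakshi–Shibata reduction, in which the catalyst binds the ketone with the alkylidene-bearing carbon as the large group and delivers hydride to one carbonyl face, setting the carbinol centre as S (trans to the side chain) by reagent control instead of relying on the ring's own bias, while the low temperature holds back uncatalysed conjugate reduction and leaves the ester untouched.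

Step 9
Reactants: 17 ethyl 3-[(1S,3S)-3-hydroxy-6,6-dimethyl-2-methylidenecyclohexyl]propanoate
Product: 18 ethyl 3-[(1S,3S)-3-(TBS-oxy)-6,6-dimethyl-2-methylidenecyclohexyl]propanoate
Conditions: TBSCl, imidazole, DMF, rt
Reagents that add atoms: tert-butyldimethylsilyl chloride, CC(C)(C)[Si](C)(C)Cl
Why: standard silylation of a secondary allylic alcohol, which masks the hydroxyl against the amide bases of the key step and is removed by fluoride at the end.

Step 10
Reactants: 18 ethyl 3-[(1S,3S)-3-(TBS-oxy)-6,6-dimethyl-2-methylidenecyclohexyl]propanoate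
Product: 19 N-methoxy-N-methyl-3-[(1S,3S)-3-(TBS-oxy)-6,6-dimethyl-2-methylidenecyclohexyl]propanamide
Conditions: MeNH(OMe)·HCl (1.5 equiv), i-PrMgCl (3 equiv), THF, −20 → 0 °C
Reagents that add atoms: N,O-dimethylhydroxylamine hydrochloride, CNOC.Cl
Why: direct aminolysis of the ester by the chloromagnesium amide of N,O-dimethylhydroxylamine (Weinreb amide formation), under which the silyl ether, the alkene and both stereocentres are inert.

Step 11
Reactants: 8 methyl 6-[3,4-bis(SEM-oxy)phenyl]-2-methyl-4-oxo-4H-pyran-3-carboxylate; 19 N-methoxy-N-methyl-3-[(1S,3S)-3-(TBS-oxy)-6,6-dimethyl-2-methylidenecyclohexyl]propanamide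
Product: 21 2-[3,4-bis(SEM-oxy)phenyl]-6-{[(1S,3S)-3-(TBS-oxy)-6,6-dimethyl-2-methylidenecyclohexyl]methyl}-5,7-dihydroxy-4H-chromen-4-one, via pyranonyl ketone 20 (not isolated)
Conditions: 8 (1.5 equiv), LDA (1.5 equiv), THF, −78 °C; 19 (1.0 equiv), −78 → −20 °C; LDA (3.5 equiv), −78 °C → rt; AcOH
Reagents that add atoms: none
Why: LDA removes a proton from the 2-methyl group of 8, which is vinylogous to both the C4 carbonyl and the C3 ester, and the lithium dienolate adds through carbon to the amide carbonyl of 19 (C7–C8 bond); excess LDA then deprotonates the adduct at C8 so that it collapses to the enolate of ketone 20, a second deprotonation at the flanking CH2 (C6) gives a dianion whose terminal carbanion attacks the neighbouring ester (C5–C6 bond), methoxide leaves and the cyclic triketone tautomerises to the aromatic 5,7-diol. The closest known reactions are the lateral lithiation–acylation of ortho-toluate esters and of 2-methyl-4-pyranones and the Claisen aromatisation of the resulting 2-oxoalkyl esters to 1,3-dihydroxyarenes (Staunton–Weinreb-type annulation, dianion chemistry of β-dicarbonyl compounds). Ring A closes in a 6-exo-trig mode at the ester carbonyl. No stereocentre is formed, and the two existing ones lie far from every acidified position. Regiochemistry needs no control, because O1, C2, C3 and C4 are already in the pyranone and the side chain can therefore end up only at C6. What must be secured is deprotonation in place of addition to the pyranone (hindered amide base at −78 °C), carbon over oxygen acylation in the closure (the last-formed carbanion of the dianion is the most nucleophilic site and aromatisation makes C-acylation irreversible), and inert protecting groups (SEM acetals and a TBS ether, none attacked by LDA or lithium methoxide).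

Step 12
Reactants: 21 2-[3,4-bis(SEM-oxy)phenyl]-6-{[(1S,3S)-3-(TBS-oxy)-6,6-dimethyl-2-methylidenecyclohexyl]methyl}-5,7-dihydroxy-4H-chromen-4-one
Product: 22 target
Conditions: TBAF (10 equiv), ethylenediamine (6 equiv), THF/DMPU, 60 °C, Ar; aq. NH4Cl
Reagents that add atoms: none
Why: fluoride attacks silicon in both SEM groups (fragmentation to fluorosilane, ethene, formaldehyde and phenoxide) and in the silyl ether in one basic, acid-free operation, so the exocyclic alkene cannot cyclise onto the 5- or 7-hydroxyl, while ethylenediamine intercepts formaldehyde before it can hydroxymethylate C8.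

**Compound list**

1 | 3,4-dihydroxybenzaldehyde | O=Cc1ccc(O)c(O)c1 | starting material
2 | 3,4-bis{[2-(trimethylsilyl)ethoxy]methoxy}benzaldehyde | O=Cc1ccc(OCOCC[Si](C)(C)C)c(OCOCC[Si](C)(C)C)c1 | intermediate
3 | 4-(2,2-dibromoethenyl)-1,2-bis{[2-(trimethylsilyl)ethoxy]methoxy}benzene | BrC(Br)=Cc1ccc(OCOCC[Si](C)(C)C)c(OCOCC[Si](C)(C)C)c1 | intermediate
4 | 3-(3,4-bis{[2-(trimethylsilyl)ethoxy]methoxy}phenyl)prop-2-ynoic acid | OC(=O)C#Cc1ccc(OCOCC[Si](C)(C)C)c(OCOCC[Si](C)(C)C)c1 | intermediate
5 | methyl acetoacetate (methyl 3-oxobutanoate) | COC(=O)CC(C)=O | starting material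
6 | 3-(3,4-bis{[2-(trimethylsilyl)ethoxy]methoxy}phenyl)prop-2-ynoyl chloride | ClC(=O)C#Cc1ccc(OCOCC[Si](C)(C)C)c(OCOCC[Si](C)(C)C)c1 | intermediate
7 | methyl 2-acetyl-5-(3,4-bis{[2-(trimethylsilyl)ethoxy]methoxy}phenyl)-3-oxopent-4-ynoate (drawn as the triketo form, enolised in solution) | COC(=O)C(C(C)=O)C(=O)C#Cc1ccc(OCOCC[Si](C)(C)C)c(OCOCC[Si](C)(C)C)c1 | intermediate
8 | methyl 6-(3,4-bis{[2-(trimethylsilyl)ethoxy]methoxy}phenyl)-2-methyl-4-oxo-4H-pyran-3-carboxylate | COC(=O)c1c(C)oc(-c2ccc(OCOCC[Si](C)(C)C)c(OCOCC[Si](C)(C)C)c2)cc1=O | intermediate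
9 | (1-ethoxycyclopropoxy)trimethylsilane | CCOC1(O[Si](C)(C)C)CC1 | starting material
10 | 4,4-dimethylcyclohex-2-en-1-one | O=C1C=CC(C)(C)CC1 | starting material
11 | bis(3-ethoxy-3-oxopropyl)zinc (zinc homoenolate, formed from two molecules of 9) | CCOC(=O)CC[Zn]CCC(=O)OCC | intermediate
12 | (3-ethoxy-3-oxopropyl)zinc (3R)-3-(3-ethoxy-3-oxopropyl)-4,4-dimethylcyclohex-1-en-1-olate (zinc enolate) | CCOC(=O)CC[Zn]OC1=C[C@@H](CCC(=O)OCC)C(C)(C)CC1 | intermediate
13 | ethyl 3-[(1R)-6,6-dimethyl-3-(trimethylsilyloxy)cyclohex-2-en-1-yl]propanoate | C[Si](C)(C)OC1=C[C@@H](CCC(=O)OCC)C(C)(C)CC1 | intermediate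
14 | ethyl 3-[(1R)-2-[(dimethylamino)methyl]-6,6-dimethyl-3-oxocyclohexyl]propanoate (epimers at C2) | CN(C)CC1[C@@H](CCC(=O)OCC)C(C)(C)CCC1=O | intermediate
15 | N-methyl ammonium iodide of 14, {[(2R)-2-(3-ethoxy-3-oxopropyl)-3,3-dimethyl-6-oxocyclohexyl]methyl}trimethylammonium iodide | C[N+](C)(C)CC1[C@@H](CCC(=O)OCC)C(C)(C)CCC1=O.[I-] | intermediate
16 | ethyl 3-[(1S)-6,6-dimethyl-2-methylidene-3-oxocyclohexyl]propanoate | C=C1[C@@H](CCC(=O)OCC)C(C)(C)CCC1=O | intermediate
17 | ethyl 3-[(1S,3S)-3-hydroxy-6,6-dimethyl-2-methylidenecyclohexyl]propanoate | C=C1[C@@H](CCC(=O)OCC)C(C)(C)CC[C@@H]1O | intermediate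
18 | ethyl 3-[(1S,3S)-3-(tert-butyldimethylsilyloxy)-6,6-dimethyl-2-methylidenecyclohexyl]propanoate | C=C1[C@@H](CCC(=O)OCC)C(C)(C)CC[C@@H]1O[Si](C)(C)C(C)(C)C | intermediate
19 | N-methoxy-N-methyl-3-[(1S,3S)-3-(tert-butyldimethylsilyloxy)-6,6-dimethyl-2-methylidenecyclohexyl]propanamide | C=C1[C@@H](CCC(=O)N(C)OC)C(C)(C)CC[C@@H]1O[Si](C)(C)C(C)(C)C | intermediate
20 | methyl 6-(3,4-bis{[2-(trimethylsilyl)ethoxy]methoxy}phenyl)-2-{4-[(1S,3S)-3-(tert-butyldimethylsilyloxy)-6,6-dimethyl-2-methylidenecyclohexyl]-2-oxobutyl}-4-oxo-4H-pyran-3-carboxylate | C=C1[C@@H](CCC(=O)Cc2oc(-c3ccc(OCOCC[Si](C)(C)C)c(OCOCC[Si](C)(C)C)c3)cc(=O)c2C(=O)OC)C(C)(C)CC[C@@H]1O[Si](C)(C)C(C)(C)C | intermediate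
21 | 2-(3,4-bis{[2-(trimethylsilyl)ethoxy]methoxy}phenyl)-6-{[(1S,3S)-3-(tert-butyldimethylsilyloxy)-6,6-dimethyl-2-methylidenecyclohexyl]methyl}-5,7-dihydroxy-4H-chromen-4-one | C=C1[C@@H](Cc2c(O)cc3oc(-c4ccc(OCOCC[Si](C)(C)C)c(OCOCC[Si](C)(C)C)c4)cc(=O)c3c2O)C(C)(C)CC[C@@H]1O[Si](C)(C)C(C)(C)C | intermediate
22 | 2-(3,4-dihydroxyphenyl)-5,7-dihydroxy-6-{[(1S,3S)-3-hydroxy-6,6-dimethyl-2-methylidenecyclohexyl]methyl}-4H-chromen-4-one | C=C1[C@@H](Cc2c(O)cc3oc(-c4ccc(O)c(O)c4)cc(=O)c3c2O)C(C)(C)CC[C@@H]1O | target

**Step count and risks**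

Total step count: 12. Longest linear sequence: 7 steps (9 → 13 → 16 → 17 → 18 → 19 → 21 → 22). The aryl branch (1 → 8) is equally long: 5 steps before the convergence, then steps 11 and 12.

Steps most likely to fail:

1. Step 11. The stabilised dienolate may add too slowly to the amide, so that both partners are recovered. The ring closure may also go through the enolate oxygen (an enol lactone) instead of through C6. The fallback separates the two bond formations and uses an aldehyde as the electrophile. It sets out from 19 and 8. Compound 19 is reduced (i-Bu2AlH, THF, −78 °C) to 3-[(1S,3S)-3-(tert-butyldimethylsilyloxy)-6,6-dimethyl-2-methylidenecyclohexyl]propanal F1. F1 is added at −78 °C to the lithium dienolate of 8 and the mixture is quenched cold with AcOH, to prevent lactonisation onto the neighbouring ester. This should give the β-hydroxy adduct methyl 6-[3,4-bis(SEM-oxy)phenyl]-2-{4-[(1S,3S)-3-(TBS-oxy)-6,6-dimethyl-2-methylidenecyclohexyl]-2-hydroxybutyl}-4-oxo-4H-pyran-3-carboxylate F2. Oxidation (Dess–Martin periodinane, NaHCO3, CH2Cl2) gives ketone 20, now isolated. Ring A is then closed under reversible alkoxide conditions (NaOMe, MeOH/THF, 40 °C), under which any enol lactone is reopened and funnelled to the aromatic product. The fallback comes back to the route at 21.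

2. Step 6. The chelated homoenolate may turn over poorly without silyl chloride activation, or the facial selectivity may be eroded next to the quaternary carbon. The fallback sets out from 9 and 10 and gives up the asymmetric addition.
   - Compound 9 is opened with ZnCl2 in Et2O and the Me3SiCl formed is left in the flask. Addition of 10, CuBr·SMe2 (cat.) and HMPA at rt (the racemic copper-catalysed, silyl-chloride-promoted homoenolate addition) should give racemic ethyl 3-[6,6-dimethyl-3-(trimethylsilyloxy)cyclohex-2-en-1-yl]propanoate F3.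
   - The conditions of step 7 lead through racemic ethyl 3-{2-[(dimethylamino)methyl]-6,6-dimethyl-3-oxocyclohexyl}propanoate F4 and its methiodide {[2-(3-ethoxy-3-oxopropyl)-3,3-dimethyl-6-oxocyclohexyl]methyl}trimethylammonium iodide F5 to racemic ethyl 3-(6,6-dimethyl-2-methylidene-3-oxocyclohexyl)propanoate F6.
   - Reduction of F6 under the conditions of step 8 should turn the two enantiomers into diastereomeric alcohols: 17 from the (S)-enone and the cis isomer ethyl 3-[(1R,3S)-3-hydroxy-6,6-dimethyl-2-methylidenecyclohexyl]propanoate F7 from the (R)-enone.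
   - Chromatographic separation and a check of enantiomeric purity bring the route back at 17.

3. Step 8. The substrate's own facial bias may oppose the catalyst and lower the facial selectivity at the carbonyl, and the borane may deliver hydride in a conjugate sense to the s-cis enone or add to the alkene. The fallback sets out from 16 and uses the substrate bias followed by inversion. Luche reduction (NaBH4, CeCl3·7H2O, MeOH, −78 °C) is expected to give mainly the cis alcohol ethyl 3-[(1S,3R)-3-hydroxy-6,6-dimethyl-2-methylidenecyclohexyl]propanoate F8. Mitsunobu inversion (4-nitrobenzoic acid, PPh3, DIAD, toluene, 0 °C → rt) should give the trans ester ethyl 3-[(1S,3S)-6,6-dimethyl-2-methylidene-3-(4-nitrobenzoyloxy)cyclohexyl]propanoate F9. Ethanolysis (K2CO3, EtOH, rt) removes the nitrobenzoate without changing the ethyl ester and comes back to the route at 17.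

Further compounds

F1 | step 11 | 3-[(1S,3S)-3-(tert-butyldimethylsilyloxy)-6,6-dimethyl-2-methylidenecyclohexyl]propanal | C=C1[C@@H](CCC=O)C(C)(C)CC[C@@H]1O[Si](C)(C)C(C)(C)C
F2 | step 11 | methyl 6-(3,4-bis{[2-(trimethylsilyl)ethoxy]methoxy}phenyl)-2-{4-[(1S,3S)-3-(tert-butyldimethylsilyloxy)-6,6-dimethyl-2-methylidenecyclohexyl]-2-hydroxybutyl}-4-oxo-4H-pyran-3-carboxylate (carbinol epimers) | C=C1[C@@H](CCC(O)Cc2oc(-c3ccc(OCOCC[Si](C)(C)C)c(OCOCC[Si](C)(C)C)c3)cc(=O)c2C(=O)OC)C(C)(C)CC[C@@H]1O[Si](C)(C)C(C)(C)C
F3 | step 6 | racemic ethyl 3-[6,6-dimethyl-3-(trimethylsilyloxy)cyclohex-2-en-1-yl]propanoate | C[Si](C)(C)OC1=CC(CCC(=O)OCC)C(C)(C)CC1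
F4 | step 6 | racemic ethyl 3-{2-[(dimethylamino)methyl]-6,6-dimethyl-3-oxocyclohexyl}propanoate | CN(C)CC1C(CCC(=O)OCC)C(C)(C)CCC1=O
F5 | step 6 | racemic {[2-(3-ethoxy-3-oxopropyl)-3,3-dimethyl-6-oxocyclohexyl]methyl}trimethylammonium iodide | C[N+](C)(C)CC1C(CCC(=O)OCC)C(C)(C)CCC1=O.[I-]
F6 | step 6 | racemic ethyl 3-(6,6-dimethyl-2-methylidene-3-oxocyclohexyl)propanoate | C=C1C(CCC(=O)OCC)C(C)(C)CCC1=O
F7 | step 6 | ethyl 3-[(1R,3S)-3-hydroxy-6,6-dimethyl-2-methylidenecyclohexyl]propanoate | C=C1[C@H](CCC(=O)OCC)C(C)(C)CC[C@@H]1O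
F8 | step 8 | ethyl 3-[(1S,3R)-3-hydroxy-6,6-dimethyl-2-methylidenecyclohexyl]propanoate | C=C1[C@@H](CCC(=O)OCC)C(C)(C)CC[C@H]1O
F9 | step 8 | ethyl 3-[(1S,3S)-6,6-dimethyl-2-methylidene-3-(4-nitrobenzoyloxy)cyclohexyl]propanoate | C=C1[C@@H](CCC(=O)OCC)C(C)(C)CC[C@@H]1OC(=O)c1ccc(cc1)[N+](=O)[O-]
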